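The route builds benzo ring A of the chroman-2-one by a [4+2] cycloaddition–aromatisation of a 4-substituted 1-methoxy-1,3-bis(trimethylsilyloxy)diene with an aryl ethynyl ketone. Ring A carries oxygen at C8a and C7, the arylethyl chain at C6 and the C4 carbon on C4a. This is the 2,4-dihydroxy-5-alkyl-acylbenzene pattern that the benzannulation gives directly: one operation forms C5–C6 and C4a–C8a and leaves the future C4 as a ketone. The precursors are the bis-silyl dienol ether of methyl 6-(3,4-dimethoxyphenyl)-3-oxohexanoate and 1-[3,4-bis(benzyloxy)phenyl]prop-2-yn-1-one. Wittig lactonisation, ligand-controlled copper hydride conjugate reduction (setting C4 as R) and hydrogenolysis finish the route.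

Key step: step 6

Assumption: (R)-DTBM-SEGPHOS on copper hydride is taken to deliver hydride to the C4 face that gives the 4R lactone; the sense is to be checked on the first run and the S ligand used if it proves opposite.

Step 1
Reactants: 1 4-(3,4-dimethoxyphenyl)butanoic acid; 2 Meldrum's acid (2,2-dimethyl-1,3-dioxane-4,6-dione)
Product: 4 methyl 6-(3,4-dimethoxyphenyl)-3-oxohexanoate, via acyl Meldrum's acid 3 (not isolated)
Conditions: DCC, DMAP, CH2Cl2, 0 °C to rt; filter, acid wash; then MeOH, reflux
Reagents that add atoms: methanol, CO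
Why: Carbodiimide-mediated C-acylation of Meldrum's acid followed by methanolysis with loss of acetone and CO2 (Meldrum's acid β-keto ester synthesis) should give the γ-substituted β-keto ester under non-basic conditions, so no elimination-prone phenethyl halide has to meet a strongly basic dianion.

Step 2
Reactants: 4 methyl 6-(3,4-dimethoxyphenyl)-3-oxohexanoate
Product: 5 methyl 6-(3,4-dimethoxyphenyl)-3-(trimethylsilyloxy)hex-2-enoate
Conditions: Me3SiCl, Et3N, toluene, rt
Reagents that add atoms: chlorotrimethylsilane, C[Si](C)(C)Cl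
Why: Soft enolisation of the β-keto ester and O-silylation (silyl enol ether formation) is standard for 1,3-dicarbonyl compounds, and the aryl methyl ethers are inert.

Step 3
Reactants: 5 methyl 6-(3,4-dimethoxyphenyl)-3-(trimethylsilyloxy)hex-2-enoate
Product: 6 1-methoxy-1,3-bis(trimethylsilyloxy)-6-(3,4-dimethoxyphenyl)hexa-1,3-diene
Conditions: LiN(iPr)2 (commercial solution), THF, −78 °C; then Me3SiCl, −78 °C to rt; salts filtered under argon, used crude
Reagents that add atoms: chlorotrimethylsilane, C[Si](C)(C)Cl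
Why: Kinetic γ-deprotonation of the β-silyloxy enoate gives the extended ester enolate, which is O-silylated to the 1,3-bis(silyloxy)diene (vinylogous silyl ketene acetal formation).

Step 4
Reactants: 7 3,4-bis(benzyloxy)benzaldehyde; 8 ethynylmagnesium bromide
Product: 9 1-[3,4-bis(benzyloxy)phenyl]prop-2-yn-1-ol (racemic)
Conditions: THF, 0 °C to rt; then aq. NH4Cl
Reagents that add atoms: none
Why: Grignard 1,2-addition of the acetylide to the aromatic aldehyde should give the propargylic alcohol, whose racemic carbinol centre is removed in the next step.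

Step 5
Reactants: 9 1-[3,4-bis(benzyloxy)phenyl]prop-2-yn-1-ol
Product: 10 1-[3,4-bis(benzyloxy)phenyl]prop-2-yn-1-one
Conditions: activated MnO2, CH2Cl2, rt
Reagents that add atoms: none
Why: MnO2 oxidation is selective for the benzylic, propargylic alcohol and should give the aryl ethynyl ketone without touching the benzyl ethers or the terminal alkyne.

Step 6
Reactants: 6 1-methoxy-1,3-bis(trimethylsilyloxy)-6-(3,4-dimethoxyphenyl)hexa-1,3-diene; 10 1-[3,4-bis(benzyloxy)phenyl]prop-2-yn-1-one
Product: 13 [3,4-bis(benzyloxy)phenyl]{5-[2-(3,4-dimethoxyphenyl)ethyl]-2,4-dihydroxyphenyl}methanone, via cyclohexadiene cycloadduct 11 (not isolated), via aryl trimethylsilyl ether 12 (not isolated)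
Conditions: 6 (1.5 equiv), toluene, 0 °C to 50 °C, argon; then 1 M HCl, THF, rt
Reagents that add atoms: none
Why: The electron-rich diene 6 and the electron-poor ynone 10 should combine in a normal-demand Diels–Alder reaction (concerted but asynchronous, or stepwise through a Mukaiyama–Michael zwitterion that closes to the same ring), in which the alkyl-bearing diene terminus bonds to the unsubstituted alkyne carbon and the ketene acetal carbon bonds to the carbonyl-bearing alkyne carbon. The closest known reaction type is the cycloaddition–aromatisation of 1-alkoxy-1,3-bis(silyloxy)dienes with acetylenic esters and ketones, which gives resorcylates and acylresorcinols. The one new ring, the carbocycle that becomes benzo ring A, closes by intermolecular [4+2] cycloaddition with both C–C bonds (future C5–C6 and C4a–C8a) made in the same operation; adduct 11 then loses Me3SiOMe from its mixed ketal carbon and tautomerises to phenol 12, which dilute acid desilylates. No stereocentre results, since the two sp3 ring carbons of 11 are flattened on aromatisation. The step needs regioselectivity (chain at C6, aroyl group on C4a), which the polarity match between the nucleophilic alkyl-bearing diene carbon and the electrophilic β-carbon of the ynone secures. It also needs ring closure through the ketene acetal carbon and not through C2 of the diene, which running the reaction thermally without a Lewis acid should favour.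

Step 7
Reactants: 13 [3,4-bis(benzyloxy)phenyl]{5-[2-(3,4-dimethoxyphenyl)ethyl]-2,4-dihydroxyphenyl}methanone
Product: 14 [3,4-bis(benzyloxy)phenyl]{4-(benzyloxy)-5-[2-(3,4-dimethoxyphenyl)ethyl]-2-hydroxyphenyl}methanone
Conditions: BnBr (1.05 equiv), K2CO3, acetone, reflux
Reagents that add atoms: benzyl bromide, BrCc1ccccc1
Why: Williamson etherification with one equivalent of halide should be selective for the phenol para to the ketone, because the ortho phenol is tied up in a strong hydrogen bond to the carbonyl and is much less nucleophilic.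

Step 8
Reactants: 14 [3,4-bis(benzyloxy)phenyl]{4-(benzyloxy)-5-[2-(3,4-dimethoxyphenyl)ethyl]-2-hydroxyphenyl}methanone
Product: 16 4-[3,4-bis(benzyloxy)phenyl]-7-(benzyloxy)-6-[2-(3,4-dimethoxyphenyl)ethyl]-2H-chromen-2-one, via hydroxy cinnamate 15 (not isolated)
Conditions: Ph3P=CHCO2Et (3 equiv), toluene or xylene, reflux
Reagents that add atoms: ethyl (triphenylphosphoranylidene)acetate, CCOC(=O)C=P(c1ccccc1)(c1ccccc1)c1ccccc1
Why: Wittig olefination of the ortho-hydroxy diaryl ketone with the stabilised ylide, followed by lactonisation of the Z hydroxy cinnamate 15 at reflux, is the established way from 2-hydroxybenzophenones to 4-arylcoumarins.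

Step 9
Reactants: 16 4-[3,4-bis(benzyloxy)phenyl]-7-(benzyloxy)-6-[2-(3,4-dimethoxyphenyl)ethyl]-2H-chromen-2-one
Product: 18 (4R)-4-[3,4-bis(benzyloxy)phenyl]-7-(benzyloxy)-6-[2-(3,4-dimethoxyphenyl)ethyl]-3,4-dihydro-2H-chromen-2-one, via boron enolate 17 (not isolated)
Conditions: CuCl (5 mol %), NaOtBu (5 mol %), (R)-DTBM-SEGPHOS (5.5 mol %), pinacolborane (1.5 equiv), toluene, rt; then aq. NH4Cl
Reagents that add atoms: none
Why: The bisphosphine-ligated copper hydride should add hydride to C4 of the coumarin (asymmetric conjugate reduction, run as a 1,4-hydroboration), with the chiral ligand on copper choosing the face of C4 and so setting the R configuration, while trapping as boron enolate 17 keeps the lactone from over-reduction until aqueous work-up.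

Step 10
Reactants: 18 (4R)-4-[3,4-bis(benzyloxy)phenyl]-7-(benzyloxy)-6-[2-(3,4-dimethoxyphenyl)ethyl]-3,4-dihydro-2H-chromen-2-one
Product: 19 (4R)-4-(3,4-dihydroxyphenyl)-6-[2-(3,4-dimethoxyphenyl)ethyl]-7-hydroxy-3,4-dihydro-2H-chromen-2-one
Conditions: H2 (1 atm), 10% Pd/C, EtOAc–THF, rt
Reagents that add atoms: none
Why: Hydrogenolysis of the three aryl benzyl ethers in a non-nucleophilic solvent should leave the lactone, the aryl methyl ethers and the C4 stereocentre (not alpha to the carbonyl, so not epimerisable) untouched.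

Compound list
1 | 4-(3,4-dimethoxyphenyl)butanoic acid | COc1ccc(CCCC(=O)O)cc1OC | starting material
2 | Meldrum's acid (2,2-dimethyl-1,3-dioxane-4,6-dione) | CC1(C)OC(=O)CC(=O)O1 | starting material
3 | 5-[4-(3,4-dimethoxyphenyl)-1-hydroxybutylidene]-2,2-dimethyl-1,3-dioxane-4,6-dione (acyl Meldrum's acid) | COc1ccc(CCCC(O)=C2C(=O)OC(C)(C)OC2=O)cc1OC | intermediate
4 | methyl 6-(3,4-dimethoxyphenyl)-3-oxohexanoate | COC(=O)CC(=O)CCCc1ccc(OC)c(OC)c1 | intermediate
5 | methyl 6-(3,4-dimethoxyphenyl)-3-(trimethylsilyloxy)hex-2-enoate (double-bond geometry not controlled) | COC(=O)C=C(CCCc1ccc(OC)c(OC)c1)O[Si](C)(C)C | intermediate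
6 | 1-methoxy-1,3-bis(trimethylsilyloxy)-6-(3,4-dimethoxyphenyl)hexa-1,3-diene (geometry not controlled, lost on aromatisation) | COC(O[Si](C)(C)C)=CC(O[Si](C)(C)C)=CCCc1ccc(OC)c(OC)c1 | intermediate
7 | 3,4-bis(benzyloxy)benzaldehyde | O=Cc1ccc(OCc2ccccc2)c(OCc2ccccc2)c1 | starting material
8 | ethynylmagnesium bromide | C#C[Mg]Br | starting material
9 | 1-[3,4-bis(benzyloxy)phenyl]prop-2-yn-1-ol (racemic) | C#CC(O)c1ccc(OCc2ccccc2)c(OCc2ccccc2)c1 | intermediate
10 | 1-[3,4-bis(benzyloxy)phenyl]prop-2-yn-1-one | C#CC(=O)c1ccc(OCc2ccccc2)c(OCc2ccccc2)c1 | intermediate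
11 | [3,4-bis(benzyloxy)phenyl]{3-[2-(3,4-dimethoxyphenyl)ethyl]-6-methoxy-4,6-bis(trimethylsilyloxy)cyclohexa-1,4-dien-1-yl}methanone (mixture of stereoisomers) | COC1(O[Si](C)(C)C)C=C(O[Si](C)(C)C)C(CCc2ccc(OC)c(OC)c2)C=C1C(=O)c1ccc(OCc2ccccc2)c(OCc2ccccc2)c1 | intermediate
12 | [3,4-bis(benzyloxy)phenyl]{5-[2-(3,4-dimethoxyphenyl)ethyl]-2-hydroxy-4-(trimethylsilyloxy)phenyl}methanone | COc1ccc(CCc2cc(C(=O)c3ccc(OCc4ccccc4)c(OCc4ccccc4)c3)c(O)cc2O[Si](C)(C)C)cc1OC | intermediate
13 | [3,4-bis(benzyloxy)phenyl]{5-[2-(3,4-dimethoxyphenyl)ethyl]-2,4-dihydroxyphenyl}methanone | O=C(c1ccc(OCc2ccccc2)c(OCc2ccccc2)c1)c1cc(CCc2ccc(OC)c(OC)c2)c(O)cc1O | intermediate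
14 | [3,4-bis(benzyloxy)phenyl]{4-(benzyloxy)-5-[2-(3,4-dimethoxyphenyl)ethyl]-2-hydroxyphenyl}methanone | COc1ccc(CCc2cc(C(=O)c3ccc(OCc4ccccc4)c(OCc4ccccc4)c3)c(O)cc2OCc2ccccc2)cc1OC | intermediate
15 | ethyl (2Z)-3-[3,4-bis(benzyloxy)phenyl]-3-{4-(benzyloxy)-5-[2-(3,4-dimethoxyphenyl)ethyl]-2-hydroxyphenyl}prop-2-enoate | CCOC(=O)/C=C(/c1ccc(OCc2ccccc2)c(OCc2ccccc2)c1)c1cc(CCc2ccc(OC)c(OC)c2)c(OCc2ccccc2)cc1O | intermediate
16 | 4-[3,4-bis(benzyloxy)phenyl]-7-(benzyloxy)-6-[2-(3,4-dimethoxyphenyl)ethyl]-2H-chromen-2-one | COc1ccc(CCc2cc3c(cc2OCc2ccccc2)OC(=O)C=C3c2ccc(OCc3ccccc3)c(OCc3ccccc3)c2)cc1OC | intermediate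
17 | (4R)-4-[3,4-bis(benzyloxy)phenyl]-7-(benzyloxy)-6-[2-(3,4-dimethoxyphenyl)ethyl]-2-[(4,4,5,5-tetramethyl-1,3,2-dioxaborolan-2-yl)oxy]-4H-chromene | COc1ccc(CCc2cc3c(cc2OCc2ccccc2)OC(OB2OC(C)(C)C(C)(C)O2)=C[C@@H]3c2ccc(OCc4ccccc4)c(OCc4ccccc4)c2)cc1OC | intermediate
18 | (4R)-4-[3,4-bis(benzyloxy)phenyl]-7-(benzyloxy)-6-[2-(3,4-dimethoxyphenyl)ethyl]-3,4-dihydro-2H-chromen-2-one | COc1ccc(CCc2cc3c(cc2OCc2ccccc2)OC(=O)C[C@@H]3c2ccc(OCc4ccccc4)c(OCc4ccccc4)c2)cc1OC | intermediate
19 | (4R)-4-(3,4-dihydroxyphenyl)-6-[2-(3,4-dimethoxyphenyl)ethyl]-7-hydroxy-3,4-dihydro-2H-chromen-2-one | COc1ccc(CCc2cc3c(cc2O)OC(=O)C[C@@H]3c2ccc(O)c(O)c2)cc1OC | target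

Total step count: 10. Longest linear sequence: 8 steps (steps 1, 2, 3, 6, 7, 8, 9, 10); the ynone branch (steps 4 and 5) joins at step 6.

Steps most likely to fail

Step 6 (benzannulation). The diene may add to the ynone in a stepwise conjugate sense without closing through the ketene acetal carbon, giving acyclic adducts or closure through C2 onto the ketone. The terminal ynone may oligomerise, the hindered 4-substituted diene may hydrolyse before it reacts, and the mixed ketal may partly lose silanol instead of Me3SiOMe and keep a methyl ether on the C8a oxygen. The fallback sets out from aldehyde 7, builds the pyranone ring on a preformed alkylresorcinol and returns at coumarin 16, bypassing steps 6 to 8. Aldehyde 7 would be homologated with ethyl diazoacetate and catalytic SnCl2 in CH2Cl2 (Roskamp reaction) to ethyl 3-[3,4-bis(benzyloxy)phenyl]-3-oxopropanoate F1. Separately, commercial 2,4-bis(benzyloxy)benzaldehyde and (3,4-dimethoxybenzyl)triphenylphosphonium bromide with KOtBu in THF (Wittig) would give 2,4-bis(benzyloxy)-1-[2-(3,4-dimethoxyphenyl)ethenyl]benzene F2 as a mixture of alkene isomers. Hydrogen over Pd/C would saturate the alkene and cleave both benzyl ethers to 4-[2-(3,4-dimethoxyphenyl)ethyl]benzene-1,3-diol F3. Pechmann condensation of F3 with F1 in CF3CO2H at rt, at the ring position para to one hydroxyl and ortho to the other, would give 4-[3,4-bis(benzyloxy)phenyl]-6-[2-(3,4-dimethoxyphenyl)ethyl]-7-hydroxy-2H-chromen-2-one F4. Benzylation of every free phenol (BnBr, K2CO3, DMF), which also restores any benzyl ether lost in the acid, would then give 16.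

Step 9 (asymmetric conjugate reduction). Facial selectivity at the β,β-diaryl acceptor may be poor or of the wrong sense, hydrocupration of the hindered trisubstituted alkene may stall, or the aryl lactone may be reduced further to the lactol. The fallback sets out from coumarin 16, replaces asymmetric catalysis by resolution and returns at target 19. Hydrogenation of 16 over Pd/C (H2 at a few bar, EtOAc–AcOH) would saturate C3–C4 and remove the three benzyl groups in one operation to give racemic 4-(3,4-dihydroxyphenyl)-6-[2-(3,4-dimethoxyphenyl)ethyl]-7-hydroxy-3,4-dihydro-2H-chromen-2-one F5. Preparative chromatography on a polysaccharide chiral stationary phase would separate the enantiomers, the R antipode being 19.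

Step 8 (Wittig lactonisation). Olefination of the ketone, which is deactivated by two para alkoxy groups and an ortho hydroxyl, may be slow, and the acrylate may form with the ester trans to the phenol ring and fail to lactonise. The fallback sets out from ketone 14, fixes the cis geometry by making the ring-closing bond intramolecularly and returns at coumarin 16. The phenol of 14 would be acylated with (diethoxyphosphoryl)acetic acid (EDC·HCl, DMAP, CH2Cl2) to 2-[3,4-bis(benzyloxy)benzoyl]-5-(benzyloxy)-4-[2-(3,4-dimethoxyphenyl)ethyl]phenyl (diethoxyphosphoryl)acetate F6. Intramolecular Horner–Wadsworth–Emmons olefination of F6 (DBU, LiCl, MeCN) would close the pyranone to 16.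

Further compounds
F1 | step 6 | ethyl 3-[3,4-bis(benzyloxy)phenyl]-3-oxopropanoate | CCOC(=O)CC(=O)c1ccc(OCc2ccccc2)c(OCc2ccccc2)c1
F2 | step 6 | 2,4-bis(benzyloxy)-1-[2-(3,4-dimethoxyphenyl)ethenyl]benzene (mixture of alkene isomers) | COc1ccc(C=Cc2ccc(OCc3ccccc3)cc2OCc2ccccc2)cc1OC
F3 | step 6 | 4-[2-(3,4-dimethoxyphenyl)ethyl]benzene-1,3-diol | COc1ccc(CCc2ccc(O)cc2O)cc1OC
F4 | step 6 | 4-[3,4-bis(benzyloxy)phenyl]-6-[2-(3,4-dimethoxyphenyl)ethyl]-7-hydroxy-2H-chromen-2-one | COc1ccc(CCc2cc3c(cc2O)OC(=O)C=C3c2ccc(OCc3ccccc3)c(OCc3ccccc3)c2)cc1OC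
F5 | step 9 | racemic 4-(3,4-dihydroxyphenyl)-6-[2-(3,4-dimethoxyphenyl)ethyl]-7-hydroxy-3,4-dihydro-2H-chromen-2-one | COc1ccc(CCc2cc3c(cc2O)OC(=O)CC3c2ccc(O)c(O)c2)cc1OC
F6 | step 8 | 2-[3,4-bis(benzyloxy)benzoyl]-5-(benzyloxy)-4-[2-(3,4-dimethoxyphenyl)ethyl]phenyl (diethoxyphosphoryl)acetate | CCOP(=O)(CC(=O)Oc1cc(OCc2ccccc2)c(CCc2ccc(OC)c(OC)c2)cc1C(=O)c1ccc(OCc2ccccc2)c(OCc2ccccc2)c1)OCC
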